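The ratio of idle complex to free catalyst equals K4 times c(added ligand), so I followed one catalyst molecule and asked how much of its time it spent free.

    substrate + free catalyst ⇌ free catalyst + intermediate (K1 = 9.89, k1 = 1.28 M⁻¹ s⁻¹)
    reagent + second catalyst + intermediate → second catalyst + target (k2 = 2.87 M⁻² s⁻¹)
    intermediate → side product (k3 = 0.00299 s⁻¹)
    free catalyst + added ligand ⇌ idle complex, settled at all times (K4 = 735 M⁻¹)

substrate 0.032 M; reagent 2.00 equiv; free catalyst 0.64 mol%; second catalyst 2 mol%; added ligand 1.2 mM

* the form that holds most of the catalyst when 20% of the substrate are converted (free catalyst / idle complex)
* its share of the catalyst then
* apparent order in free catalyst when 20% of the substrate are converted (percent change of the rate of making target for one percent more free catalyst charged)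

I first took c(added ligand) as charged, 1.2 mM. That gave 0.882 idle per free, so a free share of 53.1%. With 0.205 mM of catalyst charged, that share gave substrate a half-life of about 1.38 h by the forward step. Intermediate had a half-life of 0.0644 h by the side step, which is much shorter. So c(intermediate) followed its making, and at a given conversion the rate of making target went with c(free catalyst). With a fixed share, one percent more catalyst meant one percent more rate, and I committed to free catalyst as the main form, with order 1.

The weak link was the ligand, since idle complex holds some of it: by my reckoning at the first share 0.0960 mM, which left 1.10 mM. The free share, the part of the catalyst charged that stands as free catalyst, then became 55.2%. More catalyst on the same charge of added ligand also takes up more ligand, so the free share rises a little with the catalyst charge. Differentiating that balance raised the order to 1.04.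

The forecast gave free catalyst at 55% (53% to 57%) and order 1.04 (0.95 to 1.12), with the words “the ligand stays in excess and ties up just under half the catalyst”.

The simulation gave free catalyst at 55.1%, idle complex at 44.9%, and order 1.0. Against my 55.2%, this flask still held 55.1% as free catalyst at 3.67 h. In this flask the side step used intermediate 26 times as fast as the step to target at 0.871 h. At 25.0 h this flask held far more side product than target, with side product at 96.3% and target at 3.75%.

All constants are those of an exercise; what happens was integrated by code.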